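## Retrosynthetic overview

1. Target ⇐ phenol unmasking ⇐ aroylation of C6–OH ⇐ convex-face reduction of a C6 ketone in the cis-fused hydroazulene; the C10 isovalerate is already in place.
2. Seven-membered ring (third and last ring) ⇐ ring-closing metathesis of a C10 vinyl group and a C6 methallyl ketone held cis on the cyclopentane.
3. Both arms ⇐ one cis-fused γ-lactone (second ring, temporary): methallyl Grignard at the lactone carbonyl (C6); the lactone oxygen is O10.
4. Angular methyl (C1) and ring-fusion H (C5) ⇐ methylcuprate addition to a flat bicyclic butenolide, anti to its vinyl and isopropyl groups.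
5. Butenolide ⇐ key step: homoenolate [3+2] annulation of 1-isopropylcyclopropanol with (R)-methyl 4-hydroxyhex-5-en-2-ynoate (C1–C2 and C4–C5 bonds; cyclopentene ring formed first), then lactonisation.

Assumption: the SMILES is read literally as the cis-fused (3S,3aS,4R,8R,8aR)-octahydroazulene; "C1–C10" in the overview is daucane numbering (C1 angular-methyl carbon, C4 isopropyl carbinol, C5 ring-fusion CH, C6 benzoate carbon, C10 isovalerate carbon), and in steps 2 and 3 the ligand antipode is the one that gives the stated configuration.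

## Route

Step 1
Reactants: 1 methyl 2-methylpropanoate
Product: 2 1-(propan-2-yl)cyclopropan-1-ol
Conditions: EtMgBr (2.2 equiv), Ti(OiPr)4 (20 mol %), Et2O, 0 °C → rt; aq H2SO4
Reagents that add atoms: ethylmagnesium bromide (CC[Mg]Br)
Why: Kulinkovich cyclopropanation, in which the titanacyclopropane formed from two ethyl groups on titanium adds twice to the ester carbonyl to give the cyclopropanol (no stereocentre).

Step 2
Reactants: 3 prop-2-enal (acrolein); 4 methyl prop-2-ynoate
Product: 5 methyl (4R)-4-hydroxyhex-5-en-2-ynoate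
Conditions: Me2Zn (3 equiv), ProPhenol ligand (10 mol %), toluene, 0 °C; aq NH4Cl
Reagents that add atoms: none
Why: Zinc–ProPhenol catalysed asymmetric alkynylation (1,2-addition of the zinc alkynylide to the enal carbonyl), where the chiral dizinc pocket selects the aldehyde face and sets the future isovalerate carbinol as R.

Step 3
Reactants: 2 1-(propan-2-yl)cyclopropan-1-ol; 5 methyl (4R)-4-hydroxyhex-5-en-2-ynoate
Product: 7 (3R,6S)-3-ethenyl-6-hydroxy-6-(propan-2-yl)-3,4,5,6-tetrahydro-1H-cyclopenta[c]furan-1-one (butenolide), via hydroxy ester 6 (not isolated)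
Conditions: CoBr2 (10 mol %), chiral bisphosphine BDPP (12 mol %), Zn dust (20 mol %), DABCO (20 mol %), MeCN, 60 °C; then TsOH·H2O (5 mol %), CH2Cl2, rt
Reagents that add atoms: none
Why: Proposed new method: the low-valent cobalt alkoxide of 2 ring-opens by β-carbon elimination to a cobalt homoenolate (the ketone β-carbon becomes the nucleophile), which adds syn across the ynoate with the alkyl group going to the alkyne carbon β to the ester, and the resulting alkenylcobalt adds 5-exo to the pendant isopropyl ketone with the bisphosphine choosing the ketone face (6S); the cis ester and carbinol then lactonise, and any 6-epimer is a diastereomer removable on silica because C3 is already R; the closest known reactions are the cobalt-catalysed ring-opening [3+2] annulation of cyclopropanols with internal alkynes and bisphosphine-controlled asymmetric additions of alkenylmetals to tethered ketones.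

Step 4
Reactants: 7 (3R,6S)-3-ethenyl-6-hydroxy-6-(propan-2-yl)-3,4,5,6-tetrahydro-1H-cyclopenta[c]furan-1-one
Product: 8 (3R,3aR,6S,6aR)-3-ethenyl-6-hydroxy-3a-methyl-6-(propan-2-yl)hexahydro-1H-cyclopenta[c]furan-1-one
Conditions: Me2CuLi (3.5 equiv), Et2O, −78 → −30 °C; aq NH4Cl at −78 °C
Reagents that add atoms: lithium dimethylcuprate ([Li+].C[Cu-]C)
Why: Gilman cuprate conjugate addition to a γ-substituted butenolide, in which methyl enters the ring-fusion β-carbon anti to both the C3 vinyl and the C6 isopropyl groups (syn to the lithium alkoxide) and protonation of the lactone enolate can only give the cis-fused bicyclo[3.3.0] lactone, fixing C3a and C6a.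

Step 5
Reactants: 8 (3R,3aR,6S,6aR)-3-ethenyl-6-hydroxy-3a-methyl-6-(propan-2-yl)hexahydro-1H-cyclopenta[c]furan-1-one
Product: 9 (3R,3aR,6S,6aR)-3-ethenyl-3a-methyl-1-(2-methylprop-2-en-1-yl)-6-(propan-2-yl)hexahydro-1H-cyclopenta[c]furan-1,6-diol (cyclic hemiketal, both C1 epimers)
Conditions: 2-methylallylmagnesium chloride (2.2 equiv), THF, −78 °C; aq NH4Cl at −78 °C
Reagents that add atoms: 2-methylallylmagnesium chloride (CC(=C)C[Mg]Cl)
Why: Grignard mono-addition to a hindered γ-lactone, where the magnesium hemiketalate survives at low temperature so the methallyl ketone is obtained masked as its hemiketal (the hemiketal carbon is not a controlled stereocentre).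

Step 6
Reactants: 9 (3R,3aR,6S,6aR)-3-ethenyl-3a-methyl-1-(2-methylprop-2-en-1-yl)-6-(propan-2-yl)hexahydro-1H-cyclopenta[c]furan-1,6-diol
Product: 11 (1R)-1-[(1R,2R,3S)-3-hydroxy-1-methyl-2-(3-methylbut-3-enoyl)-3-(propan-2-yl)cyclopentyl]prop-2-en-1-yl 3-methylbutanoate, via hydroxy ketone 10 (not isolated)
Conditions: 3-methylbutanoic anhydride (2 equiv), DMAP (0.2 equiv), pyridine, CH2Cl2, 0 °C → rt
Reagents that add atoms: 3-methylbutanoic anhydride (CC(C)CC(=O)OC(=O)CC(C)C)
Why: DMAP-catalysed acyl transfer (Steglich-type) drains the ring-opened tautomer through its only acylable hydroxyl, the secondary allylic one, while both tertiary hydroxyls stay free and no stereocentre is touched.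

Step 7
Reactants: 11 (1R)-1-[(1R,2R,3S)-3-hydroxy-1-methyl-2-(3-methylbut-3-enoyl)-3-(propan-2-yl)cyclopentyl]prop-2-en-1-yl 3-methylbutanoate
Product: 12 (3S,3aR,8R,8aR)-3-hydroxy-6,8a-dimethyl-4-oxo-3-(propan-2-yl)-1,2,3,3a,4,5,8,8a-octahydroazulen-8-yl 3-methylbutanoate
Conditions: second-generation Grubbs catalyst [RuCl2(=CHPh)(H2IMes)(PCy3)] (5 mol %), CH2Cl2 (5 mM), 40 °C
Reagents that add atoms: none
Why: Ring-closing olefin metathesis between the vinyl group and the 1,1-disubstituted methallyl unit, both held cis on the cyclopentane, closes the cycloheptene with its trisubstituted olefin and releases ethene.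

Step 8
Reactants: 12 (3S,3aR,8R,8aR)-3-hydroxy-6,8a-dimethyl-4-oxo-3-(propan-2-yl)-1,2,3,3a,4,5,8,8a-octahydroazulen-8-yl 3-methylbutanoate
Product: 13 (3S,3aS,4R,8R,8aR)-3,4-dihydroxy-6,8a-dimethyl-3-(propan-2-yl)-1,2,3,3a,4,5,8,8a-octahydroazulen-8-yl 3-methylbutanoate
Conditions: NaBH4, CeCl3·7H2O, MeOH, −78 → −40 °C
Reagents that add atoms: none
Why: Luche reduction, in which hydride attacks the ketone from the convex face of the cis-fused bicycle (the face of the angular methyl and ring-fusion H, the concave face being screened by the five-membered ring and its isopropyl group), giving the 4R alcohol.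

Step 9
Reactants: 13 (3S,3aS,4R,8R,8aR)-3,4-dihydroxy-6,8a-dimethyl-3-(propan-2-yl)-1,2,3,3a,4,5,8,8a-octahydroazulen-8-yl 3-methylbutanoate
Product: 14 (3S,3aS,4R,8R,8aR)-3-hydroxy-6,8a-dimethyl-8-[(3-methylbutanoyl)oxy]-3-(propan-2-yl)-1,2,3,3a,4,5,8,8a-octahydroazulen-4-yl 4-(acetyloxy)benzoate
Conditions: 4-acetoxybenzoyl chloride (2 equiv), Et3N, DMAP (cat.), CH2Cl2, 0 °C → rt
Reagents that add atoms: 4-acetoxybenzoyl chloride (CC(=O)Oc1ccc(cc1)C(Cl)=O)
Why: DMAP-catalysed acylation of the only secondary hydroxyl with retention at C4, the tertiary carbinol being too hindered to react.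

Step 10
Reactants: 14 (3S,3aS,4R,8R,8aR)-3-hydroxy-6,8a-dimethyl-8-[(3-methylbutanoyl)oxy]-3-(propan-2-yl)-1,2,3,3a,4,5,8,8a-octahydroazulen-4-yl 4-(acetyloxy)benzoate
Product: 15 (3S,3aS,4R,8R,8aR)-3-hydroxy-6,8a-dimethyl-8-[(3-methylbutanoyl)oxy]-3-(propan-2-yl)-1,2,3,3a,4,5,8,8a-octahydroazulen-4-yl 4-hydroxybenzoate (CNP0086724.1)
Conditions: NH3 (7 M in MeOH), 0 °C, 30 min
Reagents that add atoms: none
Why: Chemoselective aminolysis of the phenolic acetate, since an aryl ester is a far better acyl donor than the alkyl benzoate or the hindered isovalerate, frees the phenol without touching any stereocentre.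

## Compound list

1 | methyl 2-methylpropanoate | COC(=O)C(C)C | starting material
2 | 1-(propan-2-yl)cyclopropan-1-ol | CC(C)C1(O)CC1 | intermediate
3 | prop-2-enal (acrolein) | C=CC=O | starting material
4 | methyl prop-2-ynoate | C#CC(=O)OC | starting material
5 | methyl (4R)-4-hydroxyhex-5-en-2-ynoate | C=C[C@@H](O)C#CC(=O)OC | intermediate
6 | methyl (5S)-5-hydroxy-2-[(1R)-1-hydroxyprop-2-en-1-yl]-5-(propan-2-yl)cyclopent-1-ene-1-carboxylate (not isolated) | C=C[C@@H](O)C1=C(C(=O)OC)[C@@](O)(C(C)C)CC1 | intermediate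
7 | (3R,6S)-3-ethenyl-6-hydroxy-6-(propan-2-yl)-3,4,5,6-tetrahydro-1H-cyclopenta[c]furan-1-one | C=C[C@H]1OC(=O)C2=C1CC[C@]2(O)C(C)C | intermediate
8 | (3R,3aR,6S,6aR)-3-ethenyl-6-hydroxy-3a-methyl-6-(propan-2-yl)hexahydro-1H-cyclopenta[c]furan-1-one | C=C[C@H]1OC(=O)[C@@H]2[C@@]1(C)CC[C@]2(O)C(C)C | intermediate
9 | (3R,3aR,6S,6aR)-3-ethenyl-3a-methyl-1-(2-methylprop-2-en-1-yl)-6-(propan-2-yl)hexahydro-1H-cyclopenta[c]furan-1,6-diol (both C1 epimers) | C=C[C@H]1OC(O)(CC(C)=C)[C@@H]2[C@@]1(C)CC[C@]2(O)C(C)C | intermediate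
10 | 1-[(1R,2R,5S)-5-hydroxy-2-[(1R)-1-hydroxyprop-2-en-1-yl]-2-methyl-5-(propan-2-yl)cyclopentyl]-3-methylbut-3-en-1-one (not isolated) | C=C[C@@H](O)[C@]1(C)CC[C@](O)(C(C)C)[C@@H]1C(=O)CC(C)=C | intermediate
11 | (1R)-1-[(1R,2R,3S)-3-hydroxy-1-methyl-2-(3-methylbut-3-enoyl)-3-(propan-2-yl)cyclopentyl]prop-2-en-1-yl 3-methylbutanoate | C=C[C@@H](OC(=O)CC(C)C)[C@]1(C)CC[C@](O)(C(C)C)[C@@H]1C(=O)CC(C)=C | intermediate
12 | (3S,3aR,8R,8aR)-3-hydroxy-6,8a-dimethyl-4-oxo-3-(propan-2-yl)-1,2,3,3a,4,5,8,8a-octahydroazulen-8-yl 3-methylbutanoate | CC1=C[C@@H](OC(=O)CC(C)C)[C@]2(C)CC[C@](O)(C(C)C)[C@@H]2C(=O)C1 | intermediate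
13 | (3S,3aS,4R,8R,8aR)-3,4-dihydroxy-6,8a-dimethyl-3-(propan-2-yl)-1,2,3,3a,4,5,8,8a-octahydroazulen-8-yl 3-methylbutanoate | CC1=C[C@@H](OC(=O)CC(C)C)[C@]2(C)CC[C@](O)(C(C)C)[C@@H]2[C@H](O)C1 | intermediate
14 | (3S,3aS,4R,8R,8aR)-3-hydroxy-6,8a-dimethyl-8-[(3-methylbutanoyl)oxy]-3-(propan-2-yl)-1,2,3,3a,4,5,8,8a-octahydroazulen-4-yl 4-(acetyloxy)benzoate | CC1=C[C@@H](OC(=O)CC(C)C)[C@]2(C)CC[C@](O)(C(C)C)[C@@H]2[C@H](OC(=O)c2ccc(OC(C)=O)cc2)C1 | intermediate
15 | (3S,3aS,4R,8R,8aR)-3-hydroxy-6,8a-dimethyl-8-[(3-methylbutanoyl)oxy]-3-(propan-2-yl)-1,2,3,3a,4,5,8,8a-octahydroazulen-4-yl 4-hydroxybenzoate | CC1=C[C@@H](OC(=O)CC(C)C)[C@]2(C)CC[C@](O)(C(C)C)[C@@H]2[C@H](OC(=O)c2ccc(O)cc2)C1 | target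

## Step count and risks

Total step count: 10. Longest linear sequence: 9 steps (steps 2–10 from 3 and 4, or steps 1 and 3–10 from 1).

**Step 3 (annulation).** The cobalt homoenolate may only alkenylate the ynoate without closing onto the ketone, or the free propargylic hydroxyl may interfere. The fallback sets out from 2 and 5 and comes back at 6. Compound 2 is opened with Et2Zn to the zinc homoenolate ethyl(4-methyl-3-oxopentyl)zinc F1. This is added across the triple bond of 5 under CuBr·SMe2 catalysis (syn-carbocupration, alkyl to the carbon β to the ester) and the alkenylmetal is quenched with iodine to give the iodo-enoate F2. Intramolecular Nozaki–Hiyama–Kishi addition of the alkenyl iodide to the isopropyl ketone (CrCl2, catalytic NiCl2, DMF) then closes the cyclopentene to 6, which lactonises to 7 as before. The two carbinol epimers are diastereomers and are separated at 7.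

**Step 4 (cuprate addition).** The cuprate may open the allylic lactone through the vinyl group (SN2′) instead of adding to the hindered butenolide. The fallback sets out from 3 and comes back at 8, carrying the vinyl group as a saturated precursor. Benzeneselenol is added to 3 to give 3-(phenylselanyl)propanal F3. The same zinc–ProPhenol alkynylation with 4 gives the selenide alkynol F4. Annulation with 2 under the step 3 conditions gives the selenide hydroxy ester F5 and, after lactonisation, the selenide butenolide F6. Me2CuLi then has no allylic leaving group to attack and gives the selenide lactone F7. Oxidation with H2O2 gives the selenoxide F8, whose syn-elimination at room temperature unveils the vinyl group and returns 8.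

**Step 5 (Grignard mono-addition).** The allylic Grignard may add twice, or the β,γ-unsaturated ketone may isomerise. The fallback sets out from 8 and comes back at 11, changing the order of events. Compound 8 is opened with MeNHOMe·HCl/Me3Al to the hydroxy Weinreb amide F9. The freed secondary hydroxyl is acylated with 3-methylbutanoic anhydride/DMAP to the ester Weinreb amide F10. 2-Methylallylmagnesium chloride at −78 °C then adds once only, at the chelating amide, and gives 11 directly, bypassing 9 and 10.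

Further compounds
F1 | step 3 | ethyl(4-methyl-3-oxopentyl)zinc | CC[Zn]CCC(=O)C(C)C
F2 | step 3 | methyl (2E)-3-[(1R)-1-hydroxyprop-2-en-1-yl]-2-iodo-7-methyl-6-oxooct-2-enoate | COC(=O)/C(I)=C(/CCC(=O)C(C)C)[C@H](O)C=C
F3 | step 4 | 3-(phenylselanyl)propanal | O=CCC[Se]c1ccccc1
F4 | step 4 | methyl (4R)-4-hydroxy-6-(phenylselanyl)hex-2-ynoate | c1ccccc1[Se]CC[C@@H](O)C#CC(=O)OC
F5 | step 4 | methyl (5S)-5-hydroxy-2-[(1R)-1-hydroxy-3-(phenylselanyl)propyl]-5-(propan-2-yl)cyclopent-1-ene-1-carboxylate | c1ccccc1[Se]CC[C@@H](O)C1=C(C(=O)OC)[C@@](O)(C(C)C)CC1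
F6 | step 4 | (3R,6S)-6-hydroxy-3-[2-(phenylselanyl)ethyl]-6-(propan-2-yl)-3,4,5,6-tetrahydro-1H-cyclopenta[c]furan-1-one | c1ccccc1[Se]CC[C@H]1OC(=O)C2=C1CC[C@]2(O)C(C)C
F7 | step 4 | (3R,3aR,6S,6aR)-6-hydroxy-3a-methyl-3-[2-(phenylselanyl)ethyl]-6-(propan-2-yl)hexahydro-1H-cyclopenta[c]furan-1-one | c1ccccc1[Se]CC[C@H]1OC(=O)[C@@H]2[C@@]1(C)CC[C@]2(O)C(C)C
F8 | step 4 | (3R,3aR,6S,6aR)-3-[2-(benzeneseleninyl)ethyl]-6-hydroxy-3a-methyl-6-(propan-2-yl)hexahydro-1H-cyclopenta[c]furan-1-one | O=[Se](c1ccccc1)CC[C@H]1OC(=O)[C@@H]2[C@@]1(C)CC[C@]2(O)C(C)C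
F9 | step 5 | (1R,2R,5S)-5-hydroxy-2-[(1R)-1-hydroxyprop-2-en-1-yl]-N-methoxy-N,2-dimethyl-5-(propan-2-yl)cyclopentane-1-carboxamide | C=C[C@@H](O)[C@]1(C)CC[C@](O)(C(C)C)[C@@H]1C(=O)N(C)OC
F10 | step 5 | (1R)-1-[(1R,2R,3S)-3-hydroxy-2-[methoxy(methyl)carbamoyl]-1-methyl-3-(propan-2-yl)cyclopentyl]prop-2-en-1-yl 3-methylbutanoate | C=C[C@@H](OC(=O)CC(C)C)[C@]1(C)CC[C@](O)(C(C)C)[C@@H]1C(=O)N(C)OC
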